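**Plan**

- Retrosynthesis: the C7 O–CH3 bond is cut first. Ring A is then cut at C7–C8 and C5–C6, which releases C6–C7 as methyl methoxyacetate and leaves C5 as an ester on C4a and C8 as a methoxymethyl group on C8a of a 4-pyranone (ring C, already carrying ring B).
- Enabling feature: every carbon of ring A bears oxygen, with C5 and C7 at carbonyl (phenol) level in a 1,3-relationship and C6 and C8 carrying OMe. Ring A is therefore a masked 1,3-dicarbonyl array flanked by two methoxylated carbanion carbons.
- Ring C is cut at O1–C2 and C4–C4a, giving methyl 4-methoxyacetoacetate and (4-methoxyphenyl)propioloyl chloride.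
- Forward order: ring B is bought with the arylpropiolic acid, ring C is closed by C-acylation and 6-endo-dig oxa-Michael addition, ring A is closed last by a Claisen/Dieckmann cascade, and one selective O-methylation finishes the route.
- Stereochemistry: the target is achiral and has no stereocentre, so none has to be set.

Key step: step 4

Remark: flavone numbering of the target is used for all ring positions. Compound 4 is drawn as its triketo tautomer but should exist as a chelated enol.

**Route**

Step 1
Reactants: 1 (4-methoxyphenyl)propiolic acid
Product: 2 (4-methoxyphenyl)propioloyl chloride
Conditions: (COCl)2 (1.2 equiv), N,N-dimethylformamide (cat.), CH2Cl2, 0 °C to rt; evaporate, use crude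
Reagents that add atoms: oxalyl chloride, ClC(=O)C(=O)Cl
Why: Acid chloride formation through the chloroiminium intermediate is standard for arylpropiolic acids, and the low temperature and absence of heating should keep HCl from adding to the triple bond.

Step 2
Reactants: 3 methyl 4-methoxyacetoacetate; 2 (4-methoxyphenyl)propioloyl chloride
Product: 4 methyl 2-(methoxyacetyl)-5-(4-methoxyphenyl)-3-oxopent-4-ynoate
Conditions: MgCl2 (1.1 equiv), pyridine (2.2 equiv), CH2Cl2, 0 °C; then 2, 0 °C to rt; 1 M HCl work-up; use crude
Reagents that add atoms: none
Why: This is the C-acylation of a chelated magnesium enolate of a β-keto ester by an acid chloride (soft enolisation); chelation should direct the acyl group to the carbon between the two carbonyls and suppress O-acylation, and the less acidic CH2OMe group should not be touched.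

Step 3
Reactants: 4 methyl 2-(methoxyacetyl)-5-(4-methoxyphenyl)-3-oxopent-4-ynoate
Product: 5 methyl 6-(4-methoxyphenyl)-2-(methoxymethyl)-4-oxo-4H-pyran-3-carboxylate
Conditions: CF3SO3H (0.2 equiv), CH2Cl2, 0 °C to rt
Reagents that add atoms: none
Why: Acid-catalysed intramolecular oxa-Michael addition (6-endo-dig) of the enol oxygen of the methoxyacetyl ketone to the protonated ynone is the known route from enolisable acyl ynones to 4-pyranones; the anisyl group stabilises positive charge at the attacked alkyne carbon, and the enol oxygen is a better nucleophile than the ester carbonyl.

Step 4
Reactants: 5 methyl 6-(4-methoxyphenyl)-2-(methoxymethyl)-4-oxo-4H-pyran-3-carboxylate; 6 methyl methoxyacetate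
Product: 8 nevadensin (5,7-dihydroxy-6,8,4'-trimethoxyflavone), via Claisen ketone 7 (not isolated)
Conditions: 5 and 6 (1.5 equiv), THF, −78 °C; LiN(SiMe3)2 (2.1 equiv, slow addition), −78 to −30 °C; then LiN(iPr)2 (2.2 equiv), −78 to 0 °C; 1 M HCl
Reagents that add atoms: none
Why: Proposed new method: the CH2 of the methoxymethyl group on C8a (future C8) is the vinylogous α-position of both the C4 ketone and the C4a ester, so LiN(SiMe3)2 should deprotonate it, and the lateral dienolate should add to the ester carbonyl of 6 and expel methoxide, a Claisen condensation that forms C8–C7 and leaves 7 as its stabilised enolate. LiN(iPr)2 should then remove a proton from the other methoxymethylene of 7 (future C6), and this more reactive terminus of the dianion should attack the C4a ester in a 6-exo-trig Dieckmann closure that forms C6–C5 and ring A; loss of methoxide and two enolisations give the aromatic bis-phenoxide, which makes the cascade irreversible. The closest known reaction type is the anionic annulation of laterally lithiated ortho-toluates, homophthalates and 2-methylchromone-3-carboxylates with esters or Michael acceptors, which ends in the same Dieckmann closure to a 1,3-dioxygenated arene; a monocyclic 4-pyranone-3-carboxylate has not been used in this role. No stereocentre is formed, because C8 of 7 is planar in the enolate and both new ring carbons end up aromatic. The step needs deprotonation of the side chain and not addition of base to C2 or C8a of the pyranone, which the hindered amide bases and the acidity of that CH2 group should secure, and it needs acylation of the dienolate to outrun enolisation of 6, which is why the first base is added slowly to the mixture of 5 and 6 so that it is always consumed by the far more acidic 5 and 7. Closure of the C6 carbanion on the C4 ketone is not possible, since it would require a bridged ring with a bridgehead double bond, so the ester is the only electrophile within reach.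

Step 5
Reactants: 8 nevadensin (5,7-dihydroxy-6,8,4'-trimethoxyflavone)
Product: 9 5-hydroxy-6,7,8,4'-tetramethoxyflavone (5-O-demethyltangeretin, the target)
Conditions: MeI (1.1 equiv), K2CO3 (1.2 equiv), acetone, 40 °C
Reagents that add atoms: iodomethane, CI
Why: Williamson etherification should take place only at the C7 hydroxyl, which is the more acidic, free phenol (vinylogous acid of the C4 carbonyl), whereas the C5 hydroxyl is held in a hydrogen bond to the C4 carbonyl and is a much poorer nucleophile.

**Compound list**

1 | (4-methoxyphenyl)propiolic acid | COc1ccc(C#CC(=O)O)cc1 | starting material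
2 | (4-methoxyphenyl)propioloyl chloride | COc1ccc(C#CC(=O)Cl)cc1 | intermediate
3 | methyl 4-methoxyacetoacetate | COCC(=O)CC(=O)OC | starting material
4 | methyl 2-(methoxyacetyl)-5-(4-methoxyphenyl)-3-oxopent-4-ynoate | COCC(=O)C(C(=O)OC)C(=O)C#Cc1ccc(OC)cc1 | intermediate
5 | methyl 6-(4-methoxyphenyl)-2-(methoxymethyl)-4-oxo-4H-pyran-3-carboxylate | COCc1oc(-c2ccc(OC)cc2)cc(=O)c1C(=O)OC | intermediate
6 | methyl methoxyacetate | COCC(=O)OC | starting material
7 | methyl 2-(1,3-dimethoxy-2-oxopropyl)-6-(4-methoxyphenyl)-4-oxo-4H-pyran-3-carboxylate (Claisen ketone, formed as its enolate, not isolated) | COCC(=O)C(OC)c1oc(-c2ccc(OC)cc2)cc(=O)c1C(=O)OC | intermediate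
8 | nevadensin (5,7-dihydroxy-6,8,4'-trimethoxyflavone) | COc1ccc(-c2cc(=O)c3c(O)c(OC)c(O)c(OC)c3o2)cc1 | intermediate
9 | 5-hydroxy-6,7,8,4'-tetramethoxyflavone | COc1ccc(-c2cc(=O)c3c(O)c(OC)c(OC)c(OC)c3o2)cc1 | target

**Step count**

Total steps: 5. Longest linear sequence: 5 steps (1 to 2 to 4 to 5 to 8 to 9); 3 and 6 enter as purchased materials.

**Steps most likely to fail**

Step 4 (the one step beyond known chemistry). Enolisation and self-condensation of ester 6 may outrun acylation of the stabilised dienolate. The cascade may also stall at the enolate of 7 if the second deprotonation or the closure is too slow, or amide or methoxide may add to the pyranone ring and open it. The fallback sets out from 5 and comes back at 8, and makes the two bonds in separate flasks by known reaction types. The lateral lithium dienolate of 5 (LiN(SiMe3)2, 1.1 equiv, THF, −78 °C) is acylated with N,2-dimethoxy-N-methylacetamide. Its chelated tetrahedral adduct releases no alkoxide and accepts no second nucleophile, and its α-protons are less acidic than those of an ester. Acidic work-up should give ketone 7, this time isolated. Ring closure is then run under thermodynamic control with NaOMe in MeOH at 50 °C. This is an intramolecular Claisen condensation of the minor C6 enolate onto the ester, as in base-mediated cyclisations of diketo esters to resorcinols, and should give 8. No compound outside the list arises on this path (entry F0).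

Step 3. The ring may close in the 5-exo-dig sense to an arylidene furanone, the ester carbonyl oxygen may take part and lead to a 2-pyranone, or the acid may hydrate the alkyne. The fallback sets out from 4 and comes back at 5, and replaces direct cyclisation by an addition–elimination sequence. Pyrrolidine (EtOH, rt) adds to the ynone in a conjugate sense to give the β-amino enone methyl (4E)-2-(methoxyacetyl)-5-(4-methoxyphenyl)-3-oxo-5-(pyrrolidin-1-yl)pent-4-enoate F1. Warming F1 in AcOH should let the enol oxygen displace pyrrolidine at the amine-bearing carbon, since the push–pull double bond isomerises freely. This fixes the ring size at six and should give 5.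

Step 2. The enolate may be O-acylated, chloride or pyridine may add to the triple bond of the acetylenic acid chloride, or 2 may decompose before it is consumed. The fallback sets out from 1 and comes back at 4; it avoids the acid chloride and changes which acyl group is introduced last. Acid 1 is activated with 1,1'-carbonyldiimidazole (THF, rt) to 1-[(4-methoxyphenyl)propioloyl]imidazole F2. F2 is condensed with the magnesium salt of monomethyl malonate (KO2CCH2CO2Me, MgCl2, Et3N, THF; decarboxylative Claisen condensation) to give methyl 5-(4-methoxyphenyl)-3-oxopent-4-ynoate F3. C-acylation of the magnesium enolate of F3 with methoxyacetyl chloride (MgCl2, pyridine, CH2Cl2, 0 °C) should give 4.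

**Further compounds**

F0 | step 4 | none | none
F1 | step 3 | methyl (4E)-2-(methoxyacetyl)-5-(4-methoxyphenyl)-3-oxo-5-(pyrrolidin-1-yl)pent-4-enoate | COCC(=O)C(C(=O)OC)C(=O)/C=C(/N1CCCC1)c1ccc(OC)cc1
F2 | step 2 | 1-[(4-methoxyphenyl)propioloyl]imidazole | COc1ccc(C#CC(=O)n2ccnc2)cc1
F3 | step 2 | methyl 5-(4-methoxyphenyl)-3-oxopent-4-ynoate | COC(=O)CC(=O)C#Cc1ccc(OC)cc1
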